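(The readings are simulated for substances that don't exist; the scatter is artificial.)

**From constants.** I have no constants, only three runs, and I must read from them what two new flasks hold.

in all of them: substrate 0.010 M

|  | coupling partner | remark | time |
|---|---|---|---|
| Monday's | 6.1 equiv | run made earlier |  |
| Friday's | 7.2 equiv | run made earlier |  |
| Sunday's | 11 equiv | run made earlier |  |
| delta | 5.00 equiv |  | 2.5 min |
| beta | 10.0 equiv |  | 2.5 min |

| run | time / s | substrate / % | product / % |
|---|---|---|---|
| Monday's | 10.0 | 90.9 | 0.4 |
| Monday's | 12.0 | 90.0 | 0.9 |
| Monday's | 20.0 | 85.4 | 1.6 |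
| Monday's | 40.0 | 77.6 | 4.0 |
| Monday's | 80.0 | 67.7 | 11.8 |
| Friday's | 10.0 | 89.9 | 0 |
| Friday's | 20.0 | 83.7 | 1.7 |
| Friday's | 40.0 | 73.3 | 4.9 |
| Friday's | 50.0 | 70.3 | 6.8 |
| Friday's | 80.0 | 63.8 | 13.8 |
| Sunday's | 15.0 | 79.9 | 1.7 |
| Sunday's | 30.0 | 67.9 | 5.1 |
| Sunday's | 50.0 | 58.7 | 11.3 |
| Sunday's | 60.0 | 55.4 | 13.3 |
| Sunday's | 80.0 | 50.5 | 19.1 |

(scatter of a reading: 0.5 percentage points)



- part of the substrate that has reacted at the end, delta
- part of the substrate that has reacted at the end, beta
- what raising the equivalents of coupling partner from its lowest to its highest value here does to the part of the substrate that has reacted (changes below 5 percentage points count as none) (it falls / it rises / no change)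

**The puzzle.** In Sunday's run, at 80.0 s, half of the substrate has gone, yet product stands at 19.1 %. The other 30.4 % is held as something else, which I take for an intermediate formed reversibly from substrate and coupling partner.

**Even point.** With c(coupling partner) at 0.110 M, multiplying by substrate over intermediate gives 0.183 M. I call this reading the even point, the level of coupling partner at which I expect intermediate and substrate to stand equal. I take c(intermediate)/c(substrate) as the partner level divided by it, r: 0.274 in delta, 0.547 in beta.

**My reckoning.** Sunday's last stretch gives product forming at 0.00855 /s from the intermediate. Substrate plus intermediate therefore shrinks, pseudo-first-order, at that constant times r/(one plus r). Monday's run shows hardly any product at 20.0 s, so I start the clock there. Dividing what remains by one plus r leaves reacted 38.2 % in delta and 56.4 % in beta, a rise of 18 percentage points.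

**The forecast.** Noting that the “missing mass reaches a plateau”, the forecast gives 37 % for delta and 57 % for beta, slightly apart from mine, and says it rises.

**The result.** Delta gives 36.6 % and beta 56.0 %: it rises, by 19 points.

    intermediate ⇌ product + by-product (K = 0.00230 M, k = 0.0100 /s)
    substrate + coupling partner ⇌ intermediate (K = 7.70 /M, k = 0.160 /M/s)
    coupling partner + by-product ⇌ idle adduct, settled at all times (K = 12.0 /M)

**Held back.** At the end of delta, intermediate over substrate is 0.286, and in beta 0.620, against my 0.274 and 0.547. The gap between the flasks comes from their difference in equivalents of coupling partner: beta stands at 56.0 %, and charged like delta it stands at 36.6 %. A neighbouring flask charged with 0.040 M of substrate at 5.00 equiv has 0.200 M of coupling partner charged, so the even point gives a ratio of 1.09. At 2.50 min that flask holds 41.2 % as intermediate against 32.8 % as substrate.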